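The route rests on cutting the bond between the spiro carbon, shared by the cyclopentane and cyclohexene rings, and the adjacent O-bearing methine of the cyclopentane. The key step exploits two facts. The spiro atom is an allylic carbon of the cyclohexene ring. It is also the fifth atom counted from that methine through the C–Me carbon and the two ring CH2 groups. An alkylidene carbene made from methyl ketone 11 therefore inserts into its tertiary allylic C–H bond. One operation closes the cyclopentene and creates the quaternary spiro stereocentre with retention. Precursor 11 is a trans-1,6-disubstituted 3-isopropylcyclohexene with a 3-oxobutyl chain, made from (R)-pulegone. The chroman is then built by hydride-controlled C–O placement and a tethered radical closure.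

Key step: step 7

Numbering: 16–29 use spiro[4.5]decane numbers. C1 is the future OCH, C2 the future C–Me quaternary carbon, C5 the spiro carbon, C6=C7 the alkene bearing isopropyl, and C10 the CHMe carbon. Compounds 30–33 use spiro[cyclohex-2-ene-1,3'-cyclopenta[b]chromene] numbers, with C3a' = OCH, C9a' = C–Me and C9' = CH–isobutyl.

Assumption: the carbinol carbons of 28 and 30 form as epimer mixtures. They are drawn without configuration because steps 15 and 17 erase them.

Step 1
Reactants: 1 (R)-(+)-pulegone
Product: 2 (3R)-3-methyl-6-(propan-2-ylidene)cyclohex-1-en-1-yl trifluoromethanesulfonate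
Conditions: LDA, THF, −78 °C; PhNTf2, −78 °C to rt
Reagents that add atoms: N-phenylbis(trifluoromethanesulfonimide), O=S(=O)(N(c1ccccc1)S(=O)(=O)C(F)(F)F)C(F)(F)F
Why: Kinetic α'-deprotonation of the cross-conjugated enone at its ring CH2 and O-sulfonylation of the lithium dienolate (enol triflate formation) leave the methyl-bearing stereocentre untouched.

Step 2
Reactants: 2 dienyl triflate
Product: 3 (3R)-3-methyl-6-oxocyclohex-1-en-1-yl trifluoromethanesulfonate
Conditions: O3 (1 equiv, dye indicator), CH2Cl2–MeOH, −78 °C; Me2S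
Reagents that add atoms: ozone, [O-][O+]=O
Why: Ozonolysis is site-selective because the tetrasubstituted isopropylidene alkene is far more electron-rich than the triflate-bearing alkene, so only acetone is excised.

Step 3
Reactants: 3 α-triflyloxy enone
Product: 4 (4R)-4-methylcyclohex-2-en-1-one
Conditions: Pd(OAc)2 (cat.), PPh3, HCO2H, Et3N, DMF, 60 °C
Reagents that add atoms: none
Why: Palladium-catalysed formate hydrogenolysis of a vinyl triflate replaces C–OTf by C–H without touching the enone or the γ-stereocentre.

Step 4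
Reactants: 4 (4R)-4-methylcyclohex-2-en-1-one; 5 2-(2-bromoethyl)-2-methyl-1,3-dioxolane
Product: 8 (3S,4R)-4-methyl-3-[2-(2-methyl-1,3-dioxolan-2-yl)ethyl]cyclohex-1-en-1-yl trifluoromethanesulfonate, via Grignard reagent 6 (not isolated), via bromomagnesium enolate 7 (not isolated)
Conditions: 5, Mg, THF, ≤25 °C; CuBr·SMe2 (cat.), 4, THF, −78 to −40 °C; Comins' reagent, −78 °C to rt
Reagents that add atoms: N-(5-chloropyridin-2-yl)bis(trifluoromethanesulfonimide), O=S(=O)(N(c1ccc(Cl)cn1)S(=O)(=O)C(F)(F)F)C(F)(F)F
Why: Copper-catalysed conjugate addition of the Grignard reagent takes place on the face opposite the neighbouring C4 methyl group, which sets the trans C3 stereocentre, and the regiodefined enolate is trapped on oxygen as the enol triflate.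

Step 5
Reactants: 8 enol triflate; 9 isopropylzinc bromide
Product: 10 2-methyl-2-{2-[(1S,6R)-6-methyl-3-(propan-2-yl)cyclohex-2-en-1-yl]ethyl}-1,3-dioxolane
Conditions: Pd(dppf)Cl2 (cat.), THF, 50 °C
Reagents that add atoms: none
Why: Negishi coupling of an alkenyl triflate with a secondary alkylzinc, in which the wide-bite-angle dppf ligand favours reductive elimination over β-hydride isomerisation, installs the isopropyl group with the alkene position fixed.

Step 6
Reactants: 10 ketal
Product: 11 4-[(1S,6R)-6-methyl-3-(propan-2-yl)cyclohex-2-en-1-yl]butan-2-one (side chain trans to the ring methyl)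
Conditions: 1 M aq HCl, THF, rt
Reagents that add atoms: water, O
Why: Mild acid hydrolysis of the dioxolane (acetal cleavage) frees the methyl ketone under conditions too weak to protonate the trisubstituted alkene.

Step 7
Reactants: 11 methyl ketone; 12 trimethylsilyldiazomethane
Product: 16 (5S,10R)-2,10-dimethyl-7-(propan-2-yl)spiro[4.5]deca-1,6-diene (C1 cis to the C10 methyl), via lithiated diazo reagent 13 (not isolated), via diazoalkene 14 (not isolated), via alkylidene carbene 15 (not isolated)
Conditions: 12, n-BuLi, THF, −78 °C; 11, −78 °C to rt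
Reagents that add atoms: none
Why: The lithiated diazo reagent 13 adds to the ketone, Peterson-type loss of lithium trimethylsilanolate gives diazoalkene 14, and loss of nitrogen leaves singlet alkylidene carbene 15 (Colvin-type carbene generation from a ketone). The closest known reaction type is the intramolecular 1,5 C–H insertion of such carbenes, which turns ketones with a δ-hydrogen into cyclopentenes. The one ring formed, the cyclopentene, closes in this 1,5 mode: the carbene carbon (future C1) bonds to ring carbon C5 while the hydrogen moves to C1 in a concerted five-membered transition state. The one new stereocentre, quaternary C5, is controlled by retention at the reacting C–H bond, so C1 occupies the site of the hydrogen that step 4 placed cis to the C10 methyl group. The step needs site selectivity (this C–H over the 1,6 positions at C6 and C10) and chemoselectivity (insertion over cyclopropanation of the ring alkene and over 1,2-methyl shift). These are secured by the five-membered geometry, by the tertiary and allylic, hence most electron-rich, character of the target C–H bond, by the absence of any δ-hydrogen on the methyl branch, and by the isopropyl group and ring constraint that keep the alkene out of reach.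

Step 8
Reactants: 16 spirodiene
Product: 18 trimethyl{[(5R,10R)-10-methyl-7-(propan-2-yl)spiro[4.5]deca-1,6-dien-2-yl]methyl}silane, via allylpotassium 17 (not isolated)
Conditions: n-BuLi, KOt-Bu, THF, −78 to −50 °C; TMSCl, −78 °C to rt
Reagents that add atoms: chlorotrimethylsilane, C[Si](C)(C)Cl
Why: Schlosser superbase metalation removes a proton from the only allylic methyl group in the molecule and the allylpotassium is silylated at its unhindered primary terminus, which marks the cyclopentene alkene and so distinguishes it from the otherwise very similar cyclohexene alkene.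

Step 9
Reactants: 18 allylsilane
Product: 20 (1S,5R,10R)-10-methyl-2-methylidene-7-(propan-2-yl)spiro[4.5]dec-6-en-1-ol, via epoxysilane 19 (not isolated)
Conditions: m-CPBA (1.0 equiv), CH2Cl2, −40 to 0 °C; TBAF, THF, 0 °C
Reagents that add atoms: 3-chloroperoxybenzoic acid, O=C(OO)c1cccc(Cl)c1
Why: Prilezhaev epoxidation picks the allylsilane alkene, whose HOMO is raised by σ(C–Si) donation, on the face syn to sp2 C6, and fluoride-triggered Peterson-like β-elimination opens the epoxysilane to put the hydroxyl on C1 and the alkene exocyclic; the C1 configuration formed here is erased in step 10.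

Step 10
Reactants: 20 allylic alcohol
Product: 21 (5R,10R)-10-methyl-2-methylidene-7-(propan-2-yl)spiro[4.5]dec-6-en-1-one
Conditions: Dess–Martin periodinane, pyridine, CH2Cl2, 0 °C; used without storage
Reagents that add atoms: none
Why: Dess–Martin oxidation of the hindered allylic alcohol under buffered conditions should give the α-methylene ketone without moving the alkene into the ring.

Step 11
Reactants: 21 α-methylene ketone
Product: 22 (1R,5R,10R)-10-methyl-2-methylidene-7-(propan-2-yl)spiro[4.5]dec-6-en-1-ol (OH on the cyclopentane face syn to C10)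
Conditions: NaBH4, CeCl3·7H2O, MeOH, −78 °C
Reagents that add atoms: none
Why: Luche 1,2-reduction delivers hydride from the face flanked by the flat vinylic C6, away from C10 and its methyl group, so the hydroxyl ends on the C10 face and C1 becomes R.

Step 12
Reactants: 23 2,6-difluoro-4-hydroxybenzaldehyde
Product: 24 4-(benzyloxy)-2,6-difluorobenzaldehyde
Conditions: BnBr, K2CO3, DMF, rt
Reagents that add atoms: benzyl bromide, BrCc1ccccc1
Why: Williamson benzylation protects the acidic para-hydroxyl and leaves two equivalent ortho fluorines, so the later substitution has no regiochemical choice.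

Step 13
Reactants: 22 (1R)-allylic alcohol; 24 4-(benzyloxy)-2,6-difluorobenzaldehyde
Product: 26 2,4-bis(benzyloxy)-6-{[(1R,5R,10R)-10-methyl-2-methylidene-7-(propan-2-yl)spiro[4.5]dec-6-en-1-yl]oxy}benzaldehyde, via fluoro aryl ether 25 (not isolated)
Conditions: 22, NaH, THF–DMF, 0 °C; 24, 0 °C to rt; then BnOH/NaH (premixed), 45 °C
Reagents that add atoms: benzyl alcohol, OCc1ccccc1
Why: Two successive SNAr displacements of fluoride ortho to a formyl activator that cannot be enolised by the alkoxide; the C1–O bond is never broken, so 1R is retained, and benzyloxide then replaces the second fluoride.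

Step 14
Reactants: 26 aldehyde; 27 isobutylmagnesium chloride
Product: 28 1-[2,4-bis(benzyloxy)-6-{[(1R,5R,10R)-10-methyl-2-methylidene-7-(propan-2-yl)spiro[4.5]dec-6-en-1-yl]oxy}phenyl]-3-methylbutan-1-ol (carbinol epimers)
Conditions: LaCl3·2LiCl, THF, 0 °C
Reagents that add atoms: none
Why: Grignard 1,2-addition to the aldehyde, with the lanthanum salt suppressing β-hydride reduction, brings in the isobutyl chain, and the carbinol epimers need no separation.

Step 15
Reactants: 28 benzylic alcohol
Product: 29 1-[2,4-bis(benzyloxy)-6-{[(1R,5R,10R)-10-methyl-2-methylidene-7-(propan-2-yl)spiro[4.5]dec-6-en-1-yl]oxy}phenyl]-3-methylbutan-1-one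
Conditions: Dess–Martin periodinane, pyridine, CH2Cl2, 0 °C to rt
Reagents that add atoms: none
Why: Buffered Dess–Martin oxidation converts the acid-labile, electron-rich benzylic alcohol into the aryl ketone without ionising it or touching either alkene.

Step 16
Reactants: 29 aryl ketone
Product: 30 (1R,3a'S,6R,9a'R)-6',8'-bis(benzyloxy)-6,9a'-dimethyl-9'-(2-methylpropyl)-3-(propan-2-yl)-1',2',9',9a'-tetrahydro-3a'H-spiro[cyclohex-2-ene-1,3'-cyclopenta[b]chromen]-9'-ol (C9' epimers, cis ring fusion)
Conditions: Fe(acac)3 (30 mol %), PhSiH3, EtOH–THF, 60 °C, degassed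
Reagents that add atoms: none
Why: Iron-hydride hydrogen atom transfer to the exposed 1,1-disubstituted alkene gives the tertiary C2 radical, which closes 6-exo on the tethered ketone (HAT-initiated alkene–ketone radical cyclisation); the short O-tether on the C10 face enforces a cis fusion and so sets the quaternary centre, while the shielded trisubstituted alkene should not accept hydrogen.

Step 17
Reactants: 30 tertiary benzylic alcohol
Product: 31 (1R,3a'R,6R,9'R,9a'S)-6',8'-bis(benzyloxy)-6,9a'-dimethyl-9'-(2-methylpropyl)-3-(propan-2-yl)-1',2',9',9a'-tetrahydro-3a'H-spiro[cyclohex-2-ene-1,3'-cyclopenta[b]chromene]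
Conditions: Et3SiH, TFA, CH2Cl2, −78 to −30 °C
Reagents that add atoms: none
Why: Ionic (Kursanov–Parnes type) deoxygenation: the trialkoxy-stabilised benzylic cation should take hydride on the convex face, anti to the pseudoaxial C1'H2 of the half-chair that keeps the spiro carbon equatorial, which sets 9'R, and the low temperature leaves the isolated alkene unprotonated.

Step 18
Reactants: 31 dibenzyl ether
Product: 32 (1R,3a'R,6R,9'R,9a'S)-6,9a'-dimethyl-9'-(2-methylpropyl)-3-(propan-2-yl)-1',2',9',9a'-tetrahydro-3a'H-spiro[cyclohex-2-ene-1,3'-cyclopenta[b]chromene]-6',8'-diol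
Conditions: H2 (1 atm), 10% Pd/C, EtOAc, rt, stopped after two equivalents of H2
Reagents that add atoms: none
Why: Hydrogenolysis of aryl benzyl ethers is fast, whereas the remaining alkene, trisubstituted and wedged between the spiro carbon and the isopropyl group, should resist hydrogenation under a balloon of hydrogen.

Step 19
Reactants: 32 dihydroxychroman
Product: 33 (1R,3a'R,6R,9'R,9a'S)-6',8'-dihydroxy-6,9a'-dimethyl-9'-(2-methylpropyl)-3-(propan-2-yl)-1',2',9',9a'-tetrahydro-3a'H-spiro[cyclohex-2-ene-1,3'-cyclopenta[b]chromene]-5',7'-dicarbaldehyde (CNP0121396.1)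
Conditions: POCl3, DMF, EtOAc, 0 °C to rt; H2O, 50 °C
Reagents that add atoms: N,N-dimethylformamide, CN(C)C=O; water, O
Why: Double Vilsmeier–Haack formylation of the free phloroglucinol-type ring fills the only two open aromatic positions (C5' and C7') in a medium that does not protonate the alkene, and hydrolysis of the bis-iminium salt gives the dialdehyde.

Compound list
1 | (R)-(+)-pulegone | C[C@@H]1CCC(=C(C)C)C(=O)C1 | starting material
2 | (3R)-3-methyl-6-(propan-2-ylidene)cyclohex-1-en-1-yl triflate | C[C@@H]1CCC(=C(C)C)C(OS(=O)(=O)C(F)(F)F)=C1 | intermediate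
3 | (3R)-3-methyl-6-oxocyclohex-1-en-1-yl triflate | C[C@@H]1CCC(=O)C(OS(=O)(=O)C(F)(F)F)=C1 | intermediate
4 | (4R)-4-methylcyclohex-2-en-1-one | C[C@@H]1CCC(=O)C=C1 | intermediate
5 | 2-(2-bromoethyl)-2-methyl-1,3-dioxolane | CC1(CCBr)OCCO1 | starting material
6 | [2-(2-methyl-1,3-dioxolan-2-yl)ethyl]magnesium bromide | CC1(CC[Mg]Br)OCCO1 | intermediate
7 | bromomagnesium enolate of the trans conjugate adduct | CC1(CC[C@@H]2C=C(O[Mg]Br)CC[C@H]2C)OCCO1 | intermediate
8 | (3S,4R)-4-methyl-3-[2-(2-methyl-1,3-dioxolan-2-yl)ethyl]cyclohex-1-en-1-yl triflate | CC1(CC[C@@H]2C=C(OS(=O)(=O)C(F)(F)F)CC[C@H]2C)OCCO1 | intermediate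
9 | isopropylzinc bromide | CC(C)[Zn]Br | starting material
10 | 2-methyl-2-{2-[(1S,6R)-6-methyl-3-(propan-2-yl)cyclohex-2-en-1-yl]ethyl}-1,3-dioxolane | CC1(CC[C@@H]2C=C(C(C)C)CC[C@H]2C)OCCO1 | intermediate
11 | 4-[(1S,6R)-6-methyl-3-(propan-2-yl)cyclohex-2-en-1-yl]butan-2-one | CC(=O)CC[C@@H]1C=C(C(C)C)CC[C@H]1C | intermediate
12 | trimethylsilyldiazomethane | C[Si](C)(C)C=[N+]=[N-] | starting material
13 | lithio(trimethylsilyl)diazomethane | C[Si](C)(C)C([Li])=[N+]=[N-] | intermediate
14 | 1-diazo-2-methyl-4-[(1S,6R)-6-methyl-3-(propan-2-yl)cyclohex-2-en-1-yl]but-1-ene | CC(CC[C@@H]1C=C(C(C)C)CC[C@H]1C)=C=[N+]=[N-] | intermediate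
15 | 2-methyl-4-[(1S,6R)-6-methyl-3-(propan-2-yl)cyclohex-2-en-1-yl]but-1-en-1-ylidene (alkylidene carbene) | CC(=[C])CC[C@@H]1C=C(C(C)C)CC[C@H]1C | intermediate
16 | (5S,10R)-2,10-dimethyl-7-(propan-2-yl)spiro[4.5]deca-1,6-diene | CC1=C[C@@]2(CC1)C=C(C(C)C)CC[C@H]2C | intermediate
17 | allylpotassium from 16, metal at the former C2 methyl carbon | [K]CC1=C[C@@]2(CC1)C=C(C(C)C)CC[C@H]2C | intermediate
18 | trimethyl{[(5R,10R)-10-methyl-7-(propan-2-yl)spiro[4.5]deca-1,6-dien-2-yl]methyl}silane | C[Si](C)(C)CC1=C[C@@]2(CC1)C=C(C(C)C)CC[C@H]2C | intermediate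
19 | 1,2-epoxy-10-methyl-7-(propan-2-yl)-2-[(trimethylsilyl)methyl]spiro[4.5]dec-6-ene, oxirane oxygen on the face syn to C6 | C[Si](C)(C)C[C@]12CC[C@]3([C@H]1O2)C=C(C(C)C)CC[C@H]3C | intermediate
20 | (1S,5R,10R)-10-methyl-2-methylidene-7-(propan-2-yl)spiro[4.5]dec-6-en-1-ol | C=C1CC[C@]2([C@H]1O)C=C(C(C)C)CC[C@H]2C | intermediate
21 | (5R,10R)-10-methyl-2-methylidene-7-(propan-2-yl)spiro[4.5]dec-6-en-1-one | C=C1CC[C@]2(C1=O)C=C(C(C)C)CC[C@H]2C | intermediate
22 | (1R,5R,10R)-10-methyl-2-methylidene-7-(propan-2-yl)spiro[4.5]dec-6-en-1-ol | C=C1CC[C@]2([C@@H]1O)C=C(C(C)C)CC[C@H]2C | intermediate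
23 | 2,6-difluoro-4-hydroxybenzaldehyde | O=Cc1c(F)cc(O)cc1F | starting material
24 | 4-(benzyloxy)-2,6-difluorobenzaldehyde | O=Cc1c(F)cc(OCc2ccccc2)cc1F | intermediate
25 | 4-(benzyloxy)-2-fluoro-6-{[(1R,5R,10R)-10-methyl-2-methylidene-7-(propan-2-yl)spiro[4.5]dec-6-en-1-yl]oxy}benzaldehyde | C=C1CC[C@]2([C@@H]1Oc1cc(OCc3ccccc3)cc(F)c1C=O)C=C(C(C)C)CC[C@H]2C | intermediate
26 | 2,4-bis(benzyloxy)-6-{[(1R,5R,10R)-10-methyl-2-methylidene-7-(propan-2-yl)spiro[4.5]dec-6-en-1-yl]oxy}benzaldehyde | C=C1CC[C@]2([C@@H]1Oc1cc(OCc3ccccc3)cc(OCc3ccccc3)c1C=O)C=C(C(C)C)CC[C@H]2C | intermediate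
27 | isobutylmagnesium chloride | CC(C)C[Mg]Cl | starting material
28 | benzylic alcohol from 26 and 27 (carbinol epimers) | C=C1CC[C@]2([C@@H]1Oc1cc(OCc3ccccc3)cc(OCc3ccccc3)c1C(O)CC(C)C)C=C(C(C)C)CC[C@H]2C | intermediate
29 | aryl isobutyl ketone | C=C1CC[C@]2([C@@H]1Oc1cc(OCc3ccccc3)cc(OCc3ccccc3)c1C(=O)CC(C)C)C=C(C(C)C)CC[C@H]2C | intermediate
30 | cis-fused 9'-hydroxy chroman, dibenzyl ether (C9' epimers) | CC(C)CC1(O)c2c(OCc3ccccc3)cc(OCc3ccccc3)cc2O[C@@H]2[C@@]1(C)CC[C@@]21C=C(C(C)C)CC[C@H]1C | intermediate
31 | (9'R)-chroman, dibenzyl ether | CC(C)C[C@H]1c2c(OCc3ccccc3)cc(OCc3ccccc3)cc2O[C@@H]2[C@@]1(C)CC[C@@]21C=C(C(C)C)CC[C@H]1C | intermediate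
32 | (9'R)-chroman-6',8'-diol | CC(C)C[C@H]1c2c(O)cc(O)cc2O[C@@H]2[C@@]1(C)CC[C@@]21C=C(C(C)C)CC[C@H]1C | intermediate
33 | CNP0121396.1 | CC(C)C[C@H]1c2c(O)c(C=O)c(O)c(C=O)c2O[C@@H]2[C@@]1(C)CC[C@@]21C=C(C(C)C)CC[C@H]1C | target

Total step count: 19. Longest linear sequence: 18 (steps 1–11 and 13–19, from (R)-pulegone).

Steps most likely to fail

1. Step 7. The strongly basic diazo anion may enolise the methyl ketone instead of adding to it. The adduct may also collapse too slowly, so that little carbene is formed and insertion is starved. The fallback generates the carbene without any carbonyl addition. It sets out from 11. Wittig chloromethylenation with Ph3P=CHCl gives the vinyl chloride 1-chloro-2-methyl-4-[(1S,6R)-6-methyl-3-(propan-2-yl)cyclohex-2-en-1-yl]but-1-ene F1 as an E/Z mixture. KHMDS in Et2O then removes the vinylic hydrogen and chloride by α-elimination, which releases carbene 15. The route is rejoined at 16.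

2. Step 16. The tertiary radical may be quenched by a second hydrogen atom before it cyclises. It may also expel the aryloxyl group faster than it adds to the crowded, electron-rich and reversibly attacked carbonyl group. The fallback replaces the radical closure by an organopalladium one and sets out from 29.
   - KHMDS and Comins' reagent give the enol triflate F2.
   - A reductive Heck cyclisation (Pd(OAc)2, PPh3, HCO2Na, DMF, 80 °C) carries out a 6-exo carbopalladation of the exocyclic alkene on the tether face.
   - This forms the same C9'–C9a' bond. The neopentyl-type CH2–Pd species has no β-hydrogen and is reduced by formate to the methyl group, giving the 9'-(2-methylpropylidene)chroman F3.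
   - Et3SiH/TFA protonates the styrene-type alkene to the same cation as in step 17. The route is rejoined at 31.

3. Step 17. Facial selectivity in the hydride capture of the benzylic cation may be poor or reversed if the cation reacts through the other half-chair.

Further compounds
F1 | step 7 | (E/Z)-1-chloro-2-methyl-4-[(1S,6R)-6-methyl-3-(propan-2-yl)cyclohex-2-en-1-yl]but-1-ene | ClC=C(C)CC[C@@H]1C=C(C(C)C)CC[C@H]1C
F2 | step 16 | enol triflate of ketone 29 (alkene geometry open) | C=C1CC[C@]2([C@@H]1Oc1cc(OCc3ccccc3)cc(OCc3ccccc3)c1C(OS(=O)(=O)C(F)(F)F)=CC(C)C)C=C(C(C)C)CC[C@H]2C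
F3 | step 16 | 6',8'-bis(benzyloxy)-9'-(2-methylpropylidene) chroman, ring fusion and spiro centre as in 31 | CC(C)C=C1c2c(OCc3ccccc3)cc(OCc3ccccc3)cc2O[C@@H]2[C@@]1(C)CC[C@@]21C=C(C(C)C)CC[C@H]1C
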